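All runs were computed on assumed constants; noise was put on by code.

Late in the south and west runs the substrate stops falling, at 8.9% and 16.5% of its charge, while the south-west run, with more solid reagent, reads 0%. You can take these plateaus as a reagent running out.

| flask | substrate | solid reagent | protic impurity | remark | time |
|---|---|---|---|---|---|
| south | 0.40 M | 0.38 M | 0.020 M | run made earlier |  |
| west | 0.40 M | 0.38 M | 0.080 M | run made earlier |  |
| south-west | 0.40 M | 0.57 M | 0.040 M | run made earlier |  |
| flask | 0.40 M | 0.380 M | 0.0400 M |  | 4.0 h |

| run | time / h | substrate / % | target / % |
|---|---|---|---|
| south | 0.200 | 18.1 | 14.9 |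
| south | 0.667 | 8.5 | 11.6 |
| south | 1.00 | 9.7 | 10.8 |
| south | 2.00 | 9.4 | 10.4 |
| south | 2.50 | 6.7 | 11.1 |
| south | 3.00 | 8.9 | 10.4 |
| west | 0.250 | 18.3 | 13.3 |
| west | 0.417 | 14.3 | 10.0 |
| west | 0.667 | 15.7 | 10.3 |
| west | 1.33 | 15.9 | 11.4 |
| west | 2.00 | 17.0 | 10.1 |
| west | 3.00 | 16.5 | 11.0 |
| south-west | 0.250 | 6.2 | 13.5 |
| south-west | 0.833 | 0 | 11.0 |
| south-west | 1.33 | 0 | 13.2 |
| south-west | 2.50 | 1.0 | 12.9 |
| south-west | 3.00 | 0 | 10.3 |

(each reading ± 1 percentage point)

- as a solid, counted per litre of solution: solid reagent
- what was read earlier has a scatter of 1 percentage point, one standard deviation
- on the list of suspects stand: substrate + partner -> intermediate + by-product; intermediate <-> target; intermediate <-> isomer of the product A; target <-> isomer of the product B; solid reagent <-> partner; partner + protic impurity -> quenched reagent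
- at the start none of the solid reagent is in solution
- the reaction counts as stopped when no species that holds the substrate changes by six tenths of a point or more over the second half of the time

1. at 4.0 h, what has stopped the reaction, if anything has (for what has run out or reacted, a solid counts together with what of it has only dissolved) (the partner has run out first / all of the substrate has reacted / forward and back rates have come level / it is still moving)
2. share of the substrate used up at 4.0 h
3. target at 4.0 h, in percent of the substrate charged

Build the flask up one process at a time. With the main step alone, one partner takes one substrate, and the solid reagent charged covers 95.0% of the substrate. Now add the protic impurity, served first: 85.0% remains. The west run shows something between. Its plateau averages 16.3%, and the balance of the solid reagent (charged equals substrate used plus impurity used) puts the impurity used at 0.0451 M of its 0.080 M.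

Let x and y be the fractions of substrate and impurity left. If both steps are first order in partner and in their own reactant, the partner cancels and x equals y to the power s. This s, the selectivity factor, is how many times faster a substrate molecule takes partner than an impurity molecule does. The west run reads s = 2.19.

In the flask the solid reagent, 0.380 M, is less than the 0.440 M of substrate and impurity together, so it is the limiting reagent. Putting the balance and s together, starting from x = 15.0%, successive passes give 10.8%, 11.4% and 11.3%. My conversion is therefore 88.7%. Target averages 11.8% in the south-west run, where the substrate reads about zero. Scaling that by conversion, I expect 10.5%.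

The forecast says the partner has run out first, with 88.3% converted and 10.7% of target, on the grounds “Impurity therefore competes with substrate for the partner”. It took s near 2, and its conversion is lower than mine.

The flask gives the partner has run out first, 88.8% and 10.8%.

    substrate + partner → intermediate + by-product (k = 4.47 M⁻¹ min⁻¹)
    intermediate ⇌ target (K = 0.440, k = 1.14 min⁻¹)
    intermediate ⇌ isomer of the product A (K = 2.10, k = 0.242 min⁻¹)
    target ⇌ isomer of the product B (K = 0.160, k = 0.947 min⁻¹)
    solid reagent ⇌ partner, rate k5*(cs5 - [partner]) while solid is left; crystals form when [partner] > cs5 (solubility = 0.200 M, k = 0.212 min⁻¹)
    partner + protic impurity → quenched reagent (k = 1.95 M⁻¹ min⁻¹)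

At 0.0837 h the flask's substrate uses partner 17 times as fast as its protic impurity does, a rate ratio that is s times the ratio of the two concentrations then. At the end the flask keeps 11% of its substrate, less than the 38% of its impurity, and the s read earlier turns that substrate figure into 36.7% of impurity. The neighbour with 0.23 M of solid reagent keeps 45% of its substrate, from which s gives 69.7% of impurity, and it holds 71%.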